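**Plan**

- Retrosynthesis: the three phenols are masked as MOM ethers, then ring C is cut at two bonds at once, O1–C8a and C4–C4a, leaving a ring A aryne (C4a≡C8a) and an (S)-3-aryl-3-oxypropanoic amide.
- Enabling feature: ring A is hexasubstituted and its neighbouring carbons C8a and C4a carry O1 and the C4 carbonyl, flanked by the C8 methyl and the C5 oxygen; both bonds can therefore be made across one aryne whose C5 oxygen steers the alkoxide to C8a.
- Ring A (steps 1–8): resorcinol; C6 prenyl by lithiation, O8a by C–H borylation/oxidation, C8 methyl and C4a silicon by two carbamate-directed lithiations, then o-silylaryl triflate 14.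
- Side chain (steps 9–12): methyl 4-hydroxybenzoate, β-keto Weinreb amide, (S)-carbinol, silyl ether 21; ring B is present from the start.
- Ring C is the only ring formed, in step 13 (annulation of 14 with 21); step 14 removes the MOM groups.
- Stereochemistry: the single stereocentre C2 is set by asymmetric transfer hydrogenation in step 11, and its C–O bond is never broken afterwards.

Key step: step 13

Remark: positions are given in flavanone numbering (O1, C2–C4, C4a, C5–C8, C8a); MOM = methoxymethyl, prenyl = 3-methylbut-2-en-1-yl. Assumption: the catalyst of step 11 reduces 19 with the facial sense usual for aryl alkyl ketones, which corresponds to (S) here.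

**Route**

Step 1
Reactants: 1 resorcinol
Product: 2 1,3-bis(methoxymethoxy)benzene
Conditions: NaH, MOMCl, DMF, 0 °C→rt
Reagents that add atoms: chloromethyl methyl ether (MOMCl), COCCl
Why: Williamson etherification of both phenoxides gives the bis-acetal, which protects O5 and O7 to the end and supplies the directing groups for the lithiation that follows.

Step 2
Reactants: 2 1,3-bis(methoxymethoxy)benzene; 3 prenyl bromide (1-bromo-3-methylbut-2-ene)
Product: 5 1,3-bis(methoxymethoxy)-2-(3-methylbut-2-en-1-yl)benzene, via 2-lithio-1,3-bis(methoxymethoxy)benzene 4 (not isolated)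
Conditions: n-BuLi, THF, 0 °C; CuI (10 mol %), 3, −78 °C→rt
Reagents that add atoms: n-butyllithium, [Li]CCCC (lithium of 4 only)
Why: Directed ortho-metalation removes the C–H flanked by both acetal oxygens, and the copper-catalysed allylation of the aryllithium by the primary bromide should occur at its α-carbon (SN2).

Step 3
Reactants: 5 1,3-bis(methoxymethoxy)-2-(3-methylbut-2-en-1-yl)benzene
Product: 7 3,5-bis(methoxymethoxy)-4-(3-methylbut-2-en-1-yl)phenol, via arylboronic acid pinacol ester 6 (not isolated)
Conditions: [Ir(OMe)(cod)]2 (1.5 mol %), dtbpy (3 mol %), B2pin2 (1.0 equiv), THF, 60 °C; then NaOH, 30% H2O2, 0 °C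
Reagents that add atoms: hydrogen peroxide, OO; bis(pinacolato)diboron, CC1(C)OB(OC1(C)C)B1OC(C)(C)C(C)(C)O1 (boron group of 6 only)
Why: Sterically governed iridium-catalysed aromatic C–H borylation should touch only the one ring C–H without an ortho substituent (para to the prenyl group), and basic peroxide oxidises the C–B bond to the phenol without attacking the unactivated trisubstituted alkene.

Step 4
Reactants: 7 3,5-bis(methoxymethoxy)-4-(3-methylbut-2-en-1-yl)phenol
Product: 8 3,5-bis(methoxymethoxy)-4-(3-methylbut-2-en-1-yl)phenyl N,N-diethylcarbamate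
Conditions: NaH, Et2NCOCl, THF, 0 °C→rt
Reagents that add atoms: N,N-diethylcarbamoyl chloride, CCN(CC)C(Cl)=O
Why: O-Carbamoylation of the sodium phenoxide marks the future O8a and installs the strongest oxygen-based directing group for the next two metalations.

Step 5
Reactants: 8 3,5-bis(methoxymethoxy)-4-(3-methylbut-2-en-1-yl)phenyl N,N-diethylcarbamate
Product: 10 3,5-bis(methoxymethoxy)-2-methyl-4-(3-methylbut-2-en-1-yl)phenyl N,N-diethylcarbamate, via 2-lithio aryl carbamate 9 (not isolated)
Conditions: s-BuLi, TMEDA, THF, −78 °C; MeI, −78 °C→rt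
Reagents that add atoms: iodomethane, CI; sec-butyllithium, CCC(C)[Li] (lithium of 9 only)
Why: Carbamate-directed ortho-metalation is unambiguous because the two free ring positions are equivalent and each lies between the carbamate and a MOM ether, and methylation at −78 °C should outrun the anionic Fries shift.

Step 6
Reactants: 10 3,5-bis(methoxymethoxy)-2-methyl-4-(3-methylbut-2-en-1-yl)phenyl N,N-diethylcarbamate
Product: 12 3,5-bis(methoxymethoxy)-2-methyl-4-(3-methylbut-2-en-1-yl)-6-(trimethylsilyl)phenyl N,N-diethylcarbamate, via 6-lithio aryl carbamate 11 (not isolated)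
Conditions: s-BuLi, TMEDA, THF, −78 °C; TMSCl, −78 °C→rt
Reagents that add atoms: chlorotrimethylsilane, C[Si](C)(C)Cl; sec-butyllithium, CCC(C)[Li] (lithium of 11 only)
Why: A second directed ortho-metalation takes the last ring C–H (kinetic ring lithiation at −78 °C is faster than lateral lithiation of the new methyl group) and the silyl chloride quench places silicon on the future C4a.

Step 7
Reactants: 12 3,5-bis(methoxymethoxy)-2-methyl-4-(3-methylbut-2-en-1-yl)-6-(trimethylsilyl)phenyl N,N-diethylcarbamate
Product: 13 3,5-bis(methoxymethoxy)-2-methyl-4-(3-methylbut-2-en-1-yl)-6-(trimethylsilyl)phenol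
Conditions: LiAlH4, THF, 0 °C→reflux; Na2SO4·10H2O quench
Reagents that add atoms: none
Why: Reductive acyl cleavage by hydride at the carbamate carbonyl expels the phenoxide, and the basic, non-acidic medium should leave the MOM acetals, the alkene and the acid-sensitive aryl–silicon bond untouched.

Step 8
Reactants: 13 3,5-bis(methoxymethoxy)-2-methyl-4-(3-methylbut-2-en-1-yl)-6-(trimethylsilyl)phenol
Product: 14 3,5-bis(methoxymethoxy)-2-methyl-4-(3-methylbut-2-en-1-yl)-6-(trimethylsilyl)phenyl trifluoromethanesulfonate
Conditions: Tf2O, pyridine, CH2Cl2, 0 °C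
Reagents that add atoms: trifluoromethanesulfonic anhydride, O=S(=O)(OS(=O)(=O)C(F)(F)F)C(F)(F)F
Why: O-Sulfonylation of the phenol under pyridine buffering gives the o-silylaryl triflate, the standard fluoride-triggered aryne precursor, with the leaving group on C8a and silicon on C4a.

Step 9
Reactants: 15 methyl 4-hydroxybenzoate
Product: 16 methyl 4-(methoxymethoxy)benzoate
Conditions: NaH, MOMCl, DMF, 0 °C→rt
Reagents that add atoms: chloromethyl methyl ether (MOMCl), COCCl
Why: Williamson etherification protects the 4′-oxygen with the same acetal as ring A, so that one acid treatment frees all three phenols at the end.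

Step 10
Reactants: 16 methyl 4-(methoxymethoxy)benzoate; 17 N-methoxy-N-methylacetamide
Product: 19 N-methoxy-3-[4-(methoxymethoxy)phenyl]-N-methyl-3-oxopropanamide, via lithium enolate of the acetamide 18 (not isolated)
Conditions: LDA (2.2 equiv), 17, THF, −78 °C; then 16, −78→0 °C; sat. aq NH4Cl
Reagents that add atoms: lithium diisopropylamide, CC(C)N([Li])C(C)C (lithium of 18 only)
Why: Crossed Claisen condensation of the pre-formed amide enolate with a non-enolisable ester is driven to completion by deprotonation of the β-keto amide product by the second equivalent of base.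

Step 11
Reactants: 19 N-methoxy-3-[4-(methoxymethoxy)phenyl]-N-methyl-3-oxopropanamide
Product: 20 (3S)-3-hydroxy-N-methoxy-3-[4-(methoxymethoxy)phenyl]-N-methylpropanamide
Conditions: RuCl(p-cymene)[(S,S)-TsDPEN] (1 mol %), HCO2H/Et3N (5:2), EtOAc, 30 °C
Reagents that add atoms: none
Why: Noyori–Ikariya asymmetric transfer hydrogenation of the aryl ketone, in which the (S,S) ligand holds the aryl group against the arene ligand and hydride adds to one face only, should set the (S) carbinol that becomes C2 under buffered conditions that keep the electron-rich benzylic alcohol from ionising.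

Step 12
Reactants: 20 (3S)-3-hydroxy-N-methoxy-3-[4-(methoxymethoxy)phenyl]-N-methylpropanamide
Product: 21 (3S)-N-methoxy-3-[4-(methoxymethoxy)phenyl]-N-methyl-3-[(trimethylsilyl)oxy]propanamide
Conditions: TMSCl, imidazole, CH2Cl2, 0 °C; non-aqueous work-up
Reagents that add atoms: chlorotrimethylsilane, C[Si](C)(C)Cl
Why: O-Silylation removes the only O–H proton of the nucleophile and turns the hydroxyl into an alkoxide that fluoride can release in the flask.

Step 13
Reactants: 14 3,5-bis(methoxymethoxy)-2-methyl-4-(3-methylbut-2-en-1-yl)-6-(trimethylsilyl)phenyl trifluoromethanesulfonate; 21 (3S)-N-methoxy-3-[4-(methoxymethoxy)phenyl]-N-methyl-3-[(trimethylsilyl)oxy]propanamide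
Product: 25 (2S)-5,7-bis(methoxymethoxy)-2-[4-(methoxymethoxy)phenyl]-8-methyl-6-(3-methylbut-2-en-1-yl)-2,3-dihydro-4H-chromen-4-one, via caesium alkoxide 22 (not isolated), via ring A aryne 23 (not isolated), via caesium hemiaminal alkoxide 24 (not isolated)
Conditions: 21 (1.3 equiv), CsF (3 equiv), 18-crown-6 (3 equiv), THF, 0 °C→rt; then sat. aq NH4Cl, 0 °C
Reagents that add atoms: caesium fluoride, [Cs+].[F-] (caesium of 22 and 24 only)
Why: Proposed new method: fluoride removes the silyl groups of both partners, so that alkoxide 22 and aryne 23 meet in a medium without any O–H bond; the alkoxide oxygen bonds to C8a, and the C4a carbanion so formed, with no proton within reach, adds to the Weinreb carbonyl to give hemiaminal alkoxide 24, which keeps C4 tetrahedral until the aqueous quench releases ketone 25. The closest known reaction type is the fluoride-induced annulation of arynes with salicylate esters to xanthones (O-arylation, then intramolecular acyl substitution by the aryl anion), extended here from a phenoxide to an aliphatic alkoxide unmasked from its silyl ether. Ring C closes by 6-exo-trig attack of C4a on the amide carbonyl. No lasting stereocentre is created (the C4 centre of 24 disappears on hydrolysis) and the C2–O bond is never broken, so C2 keeps the S configuration from step 11; because neither an enolisable ketone nor free methoxide is present before the quench, ring opening to the chalcone, the usual racemisation path of flavanones in base, should be shut off. The selectivity needed is bonding of oxygen to C8a and not to C4a, and it is secured by the inductively withdrawing C5 oxygen next to C4a, which distorts the aryne so that the nucleophile adds to the remote carbon and the negative charge develops beside oxygen, a bias that should outweigh the small steric effect of the C8 methyl. The amide was chosen over an ester because its less acidic α-hydrogens and poorer enolate leaving group should also slow retro-aldol cleavage of the alkoxide and proton transfer to the aryl anion.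

Step 14
Reactants: 25 (2S)-5,7-bis(methoxymethoxy)-2-[4-(methoxymethoxy)phenyl]-8-methyl-6-(3-methylbut-2-en-1-yl)-2,3-dihydro-4H-chromen-4-one
Product: 26 (2S)-5,7-dihydroxy-2-(4-hydroxyphenyl)-8-methyl-6-(3-methylbut-2-en-1-yl)-2,3-dihydro-4H-chromen-4-one
Conditions: 3 M aq HCl, MeOH, rt→40 °C
Reagents that add atoms: none
Why: Acid-catalysed acetal exchange with methanol frees the three phenols under conditions customary for prenylated flavanones, mild enough that the prenyl group should not cyclise onto the neighbouring phenols and that C2, which epimerises only through base-induced ring opening, is not touched.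

**Compound list**

1 | resorcinol (benzene-1,3-diol) | Oc1cccc(O)c1 | starting material
2 | 1,3-bis(methoxymethoxy)benzene | COCOc1cccc(OCOC)c1 | intermediate
3 | prenyl bromide (1-bromo-3-methylbut-2-ene) | CC(C)=CCBr | starting material
4 | 2-lithio-1,3-bis(methoxymethoxy)benzene | [Li]c1c(OCOC)cccc1OCOC | intermediate
5 | 1,3-bis(methoxymethoxy)-2-(3-methylbut-2-en-1-yl)benzene | CC(C)=CCc1c(OCOC)cccc1OCOC | intermediate
6 | 2-[3,5-bis(methoxymethoxy)-4-(3-methylbut-2-en-1-yl)phenyl]-4,4,5,5-tetramethyl-1,3,2-dioxaborolane | CC(C)=CCc1c(OCOC)cc(cc1OCOC)B1OC(C)(C)C(C)(C)O1 | intermediate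
7 | 3,5-bis(methoxymethoxy)-4-(3-methylbut-2-en-1-yl)phenol | CC(C)=CCc1c(OCOC)cc(O)cc1OCOC | intermediate
8 | 3,5-bis(methoxymethoxy)-4-(3-methylbut-2-en-1-yl)phenyl N,N-diethylcarbamate | CCN(CC)C(=O)Oc1cc(OCOC)c(CC=C(C)C)c(OCOC)c1 | intermediate
9 | 2-lithio-3,5-bis(methoxymethoxy)-4-(3-methylbut-2-en-1-yl)phenyl N,N-diethylcarbamate | CCN(CC)C(=O)Oc1cc(OCOC)c(CC=C(C)C)c(OCOC)c1[Li] | intermediate
10 | 3,5-bis(methoxymethoxy)-2-methyl-4-(3-methylbut-2-en-1-yl)phenyl N,N-diethylcarbamate | CCN(CC)C(=O)Oc1cc(OCOC)c(CC=C(C)C)c(OCOC)c1C | intermediate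
11 | 6-lithio-3,5-bis(methoxymethoxy)-2-methyl-4-(3-methylbut-2-en-1-yl)phenyl N,N-diethylcarbamate | CCN(CC)C(=O)Oc1c([Li])c(OCOC)c(CC=C(C)C)c(OCOC)c1C | intermediate
12 | 3,5-bis(methoxymethoxy)-2-methyl-4-(3-methylbut-2-en-1-yl)-6-(trimethylsilyl)phenyl N,N-diethylcarbamate | CCN(CC)C(=O)Oc1c([Si](C)(C)C)c(OCOC)c(CC=C(C)C)c(OCOC)c1C | intermediate
13 | 3,5-bis(methoxymethoxy)-2-methyl-4-(3-methylbut-2-en-1-yl)-6-(trimethylsilyl)phenol | CC(C)=CCc1c(OCOC)c(C)c(O)c([Si](C)(C)C)c1OCOC | intermediate
14 | 3,5-bis(methoxymethoxy)-2-methyl-4-(3-methylbut-2-en-1-yl)-6-(trimethylsilyl)phenyl trifluoromethanesulfonate | CC(C)=CCc1c(OCOC)c(C)c(OS(=O)(=O)C(F)(F)F)c([Si](C)(C)C)c1OCOC | intermediate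
15 | methyl 4-hydroxybenzoate | COC(=O)c1ccc(O)cc1 | starting material
16 | methyl 4-(methoxymethoxy)benzoate | COCOc1ccc(cc1)C(=O)OC | intermediate
17 | N-methoxy-N-methylacetamide | CC(=O)N(C)OC | starting material
18 | lithium 1-[methoxy(methyl)amino]ethen-1-olate (lithium enolate of 17) | C=C(O[Li])N(C)OC | intermediate
19 | N-methoxy-3-[4-(methoxymethoxy)phenyl]-N-methyl-3-oxopropanamide | CON(C)C(=O)CC(=O)c1ccc(OCOC)cc1 | intermediate
20 | (3S)-3-hydroxy-N-methoxy-3-[4-(methoxymethoxy)phenyl]-N-methylpropanamide | CON(C)C(=O)C[C@@H](c1ccc(OCOC)cc1)O | intermediate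
21 | (3S)-N-methoxy-3-[4-(methoxymethoxy)phenyl]-N-methyl-3-[(trimethylsilyl)oxy]propanamide | CON(C)C(=O)C[C@@H](c1ccc(OCOC)cc1)O[Si](C)(C)C | intermediate
22 | caesium (1S)-3-[methoxy(methyl)amino]-1-[4-(methoxymethoxy)phenyl]-3-oxopropan-1-olate | CON(C)C(=O)C[C@@H](c1ccc(OCOC)cc1)[O-].[Cs+] | intermediate
23 | 3,5-bis(methoxymethoxy)-6-methyl-4-(3-methylbut-2-en-1-yl)-1,2-didehydrobenzene (ring A C4a≡C8a aryne) | CC(C)=CCC1=C(OCOC)C#CC(C)=C1OCOC | intermediate
24 | caesium (2S)-4-[methoxy(methyl)amino]-5,7-bis(methoxymethoxy)-2-[4-(methoxymethoxy)phenyl]-8-methyl-6-(3-methylbut-2-en-1-yl)-3,4-dihydro-2H-chromen-4-olate (both C4 epimers) | CC(C)=CCc1c(OCOC)c(C)c2c(c1OCOC)C([O-])(N(C)OC)C[C@@H](c1ccc(OCOC)cc1)O2.[Cs+] | intermediate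
25 | (2S)-5,7-bis(methoxymethoxy)-2-[4-(methoxymethoxy)phenyl]-8-methyl-6-(3-methylbut-2-en-1-yl)-2,3-dihydro-4H-chromen-4-one | CC(C)=CCc1c(OCOC)c(C)c2c(c1OCOC)C(=O)C[C@@H](c1ccc(OCOC)cc1)O2 | intermediate
26 | (2S)-5,7-dihydroxy-2-(4-hydroxyphenyl)-8-methyl-6-(3-methylbut-2-en-1-yl)-2,3-dihydro-4H-chromen-4-one (5,7,4′-trihydroxy-8-methyl-6-prenylflavanone) | CC(C)=CCc1c(O)c(C)c2c(c1O)C(=O)C[C@@H](c1ccc(O)cc1)O2 | target

**Step count and risks**

Total: 14 steps. Longest linear sequence: 10 steps (steps 1–8, 13, 14); the side chain takes 4 steps (9–12) before the union.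

Most likely to fail:

1. Step 13. The released alkoxide may fragment by retro-aldol cleavage or be re-silylated faster than it meets the aryne, and the aryl anion may be protonated (by the α-methylene group or by traces of water) before it reaches the amide carbonyl, so that ring C does not close. The fallback uses known reactions only, sets out from 14 and comes back at 25. The aryne is released from 14 with CsF in hot THF in the presence of acetic acid; insertion of the aryne into the C–O bond of the carboxylic acid (O-arylation at C8a, then 1,3-acyl shift to C4a, the same regiochemical bias) should give 1-[2-hydroxy-4,6-bis(methoxymethoxy)-3-methyl-5-(3-methylbut-2-en-1-yl)phenyl]ethan-1-one F1. Condensation with DMF dimethyl acetal gives (2E)-3-(dimethylamino)-1-[2-hydroxy-4,6-bis(methoxymethoxy)-3-methyl-5-(3-methylbut-2-en-1-yl)phenyl]prop-2-en-1-one F2, which closes with loss of dimethylamine (PPTS or silica gel) to 5,7-bis(methoxymethoxy)-8-methyl-6-(3-methylbut-2-en-1-yl)-4H-chromen-4-one F3. Rhodium-catalysed asymmetric 1,4-addition of 4-(methoxymethoxy)phenylboronic acid ([Rh(OH)(cod)]2, a chiral biaryl bisphosphine, aqueous toluene), with the ligand antipode that gives the 2S product, then leads to 25. In this variant ring C is closed before C2 is set, and the stereocentre comes from the rhodium catalyst instead of step 11.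

2. Step 3. The prenyl alkene may interfere with the borylation (hydroboration by the pinacolborane formed, allylic or vinylic borylation, or binding to the catalyst). The fallback sets out from 2 and comes back at 7, placing the oxygen before the alkene is present. Compound 2 is borylated under the same catalysis at its only unhindered C–H to give 2-[3,5-bis(methoxymethoxy)phenyl]-4,4,5,5-tetramethyl-1,3,2-dioxaborolane F4, and basic peroxide gives 3,5-bis(methoxymethoxy)phenol F5. Silylation with TIPSCl and imidazole gives [3,5-bis(methoxymethoxy)phenoxy]tri(propan-2-yl)silane F6, whose bulky silyl ether shields its own ortho positions. Lithiation between the two acetal oxygens with n-BuLi and CuI-catalysed coupling with 3 gives [3,5-bis(methoxymethoxy)-4-(3-methylbut-2-en-1-yl)phenoxy]tri(propan-2-yl)silane F7, and TBAF in THF frees phenol 7.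

3. Step 7. Hydride may fail to reach the carbamate carbonyl, which is shielded by the ortho methyl and trimethylsilyl groups, or the forcing conditions and the work-up may cleave the aryl–silicon bond. The fallback sets out from 10 and comes back at 13, removing the carbamate before silicon is introduced. LiAlH4 cleaves the less hindered carbamate 10 to 3,5-bis(methoxymethoxy)-2-methyl-4-(3-methylbut-2-en-1-yl)phenol F8. NBS in CH2Cl2 at −78 °C brominates the single free ring position to give 2-bromo-3,5-bis(methoxymethoxy)-6-methyl-4-(3-methylbut-2-en-1-yl)phenol F9. Hexamethyldisilazane silylates the oxygen to give [2-bromo-3,5-bis(methoxymethoxy)-6-methyl-4-(3-methylbut-2-en-1-yl)phenoxy]trimethylsilane F10. n-BuLi at −78 °C then effects bromine–lithium exchange and the 1,3 O→C silyl shift (retro-Brook rearrangement), and aqueous quench gives phenol 13, which re-enters at step 8.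

Further compounds
F1 | step 13 | 1-[2-hydroxy-4,6-bis(methoxymethoxy)-3-methyl-5-(3-methylbut-2-en-1-yl)phenyl]ethan-1-one | CC(C)=CCc1c(OCOC)c(C)c(O)c(C(C)=O)c1OCOC
F2 | step 13 | (2E)-3-(dimethylamino)-1-[2-hydroxy-4,6-bis(methoxymethoxy)-3-methyl-5-(3-methylbut-2-en-1-yl)phenyl]prop-2-en-1-one | CC(C)=CCc1c(OCOC)c(C)c(O)c(C(=O)/C=C/N(C)C)c1OCOC
F3 | step 13 | 5,7-bis(methoxymethoxy)-8-methyl-6-(3-methylbut-2-en-1-yl)-4H-chromen-4-one | CC(C)=CCc1c(OCOC)c(C)c2occc(=O)c2c1OCOC
F4 | step 3 | 2-[3,5-bis(methoxymethoxy)phenyl]-4,4,5,5-tetramethyl-1,3,2-dioxaborolane | COCOc1cc(OCOC)cc(c1)B1OC(C)(C)C(C)(C)O1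
F5 | step 3 | 3,5-bis(methoxymethoxy)phenol | COCOc1cc(O)cc(OCOC)c1
F6 | step 3 | [3,5-bis(methoxymethoxy)phenoxy]tri(propan-2-yl)silane | COCOc1cc(OCOC)cc(O[Si](C(C)C)(C(C)C)C(C)C)c1
F7 | step 3 | [3,5-bis(methoxymethoxy)-4-(3-methylbut-2-en-1-yl)phenoxy]tri(propan-2-yl)silane | CC(C)=CCc1c(OCOC)cc(O[Si](C(C)C)(C(C)C)C(C)C)cc1OCOC
F8 | step 7 | 3,5-bis(methoxymethoxy)-2-methyl-4-(3-methylbut-2-en-1-yl)phenol | CC(C)=CCc1c(OCOC)cc(O)c(C)c1OCOC
F9 | step 7 | 2-bromo-3,5-bis(methoxymethoxy)-6-methyl-4-(3-methylbut-2-en-1-yl)phenol | CC(C)=CCc1c(OCOC)c(Br)c(O)c(C)c1OCOC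
F10 | step 7 | [2-bromo-3,5-bis(methoxymethoxy)-6-methyl-4-(3-methylbut-2-en-1-yl)phenoxy]trimethylsilane | CC(C)=CCc1c(OCOC)c(Br)c(O[Si](C)(C)C)c(C)c1OCOC
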